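Numbering used throughout: C1 = methyl-bearing ring-fusion carbon, C2 and C3 = cyclopentane CH2, C4 = isopropyl carbinol, C5 = ring-fusion CH, C6 = acyloxy CH, C7 = CH2, C8 = methyl carbinol, C9 = CHOH, C10 = CH2. Ring A is the cyclopentane C1–C5, ring B the cycloheptane C1, C5–C10. β is the face of the C1 methyl group, α the opposite face.

## The problem

The target is a trans-fused bicyclo[5.3.0]decane in which ring A and ring B share the C1–C5 bond, with the angular methyl (β) and H5 (α) on opposite faces. Six stereocentres have to be set: the all-carbon quaternary C1, the tertiary carbinols C4 and C8, the ring-fusion C5, and the secondary carbinols C6 (acylated) and C9. C1 cannot be corrected once made, so it must be set first and in the absolute sense. Once the ring fusion is trans, the axial C1 methyl covers the β face of ring B, which can steer an epoxidation at C8=C9, and a free 4β-hydroxyl can deliver hydride to C6. C4 itself is the awkward centre: while C5 is planar, the two faces at C4 differ only by a methyl group versus a ring CH2 on C1, so C4 needs a relay of its own. The 8β,9α-diol is trans and calls for anti opening of an epoxide. Several groups are fragile: the aldol unit C4(OH)–C5H–C6=O (retro-aldol, loss of water), a β,γ-unsaturated ketone on the way to C8=C9, an acid-labile trisubstituted epoxide close to the C4 hydroxyl, and the aryl ester with its free phenol late in the route. The feature that opens the skeleton is that C1 is the β-carbon of a cross-conjugated dienone C2=C3–C4(=O)–C5=C1 whose α-carbon C5 carries the oxygenated C6. A 4π closure then forms C1–C2 and ring A, and a stereocentre at C6 sits beside the reacting terminus and can afterwards be given up as a C5=C6 enol ether that keeps the C4 and C6 oxygens distinct.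

## Retrosynthesis

**Phenol and diol.** Target 26 is traced to its benzyl ether 25 (aryl O–benzyl bond), because the phenol must be masked during acylation and hydrogenolysis is harmless once no alkene is left. In 25 the C8–OH bond is cut, leading to the 8α,9α-epoxide 24. Dihydroxylation of an alkene would give the cis-diol; anti opening of the α-epoxide at the tertiary C8 gives 8β-OH and leaves 9α-O. The forward step asks that external water outrun the 4β-hydroxyl and proton loss.

**Ester and epoxide.** The ester C6–O acyl bond of 24 is cut to the epoxy diol 22 and the acid 23. Acylation is placed before hydrolysis so that C6–OH is the only secondary hydroxyl present. The epoxide C–O bonds of 22 are then cut to the alkene 21. The forward epoxidation must come from the α face, which the axial C1 methyl should enforce.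

**Ring B functionality.** Ring B is bought bare, so the C6 carbonyl is its only handle. Diol 21 comes from hydroxy ketone 20 by cutting C6–H; hydride delivered internally from the 4β-hydroxyl is the one approach not blocked by the C1 methyl. Ketone 20 is the desilylated form of 19, and 19 is the deconjugated isomer of enone 18. In 18 the C8–CH3 bond is cut (conjugate addition, then re-oxidation) back to enone 16, and 16 comes from the saturated ketone 14 by dehydrogenation at C7–C8. Each step is a standard enone operation; the price is their number.

**The aldol unit.** Direct addition of an isopropyl nucleophile to the C4 carbonyl of the planar bicycle 8 would leave the C4 configuration to a methyl-versus-CH2 difference. Instead the C4–O bond and C5–H of 14 are traced to the epoxy ketone 13 (reductive cleavage of Cα–O). Ketone 13 comes from the epoxy alcohol 12, and 12 from the allylic alcohol 11, whose 6β-hydroxyl directs oxygen to the β face of C4=C5. The carbinol of 11 is set by a chiral reducing catalyst on enone 10, independently of the weak bias of C1. This costs four steps and buys a C4 configuration that rests on reagent control and an intramolecular delivery.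

**Isopropyl group.** The C4–isopropyl bond of 10 is cut to the vinylogous silyl ester 8. Addition to the C4 carbonyl followed by acid gives the transposed enone, and the configuration of the adduct 9 is irrelevant.

**Ring A.** The C1–C2 bond of 8 is cut, opening ring A to the cycloheptenyl vinyl ketone 7. This is preferred to cuts at C4–C5 or C1–C10 because it creates the quaternary centre and the ring in one step from a monocycle with a single stereocentre. The forward reaction must show torquoselectivity at C1 and must end by loss of the C6 proton.

**Dienone assembly.** The C4–C5 bond of 7 is cut to the vinyllithium 6 and the acrylamide 5. Lithium reagent 6 comes from the iodide 4, its alcohol 3 from the iodo enone 2 by asymmetric reduction, and 2 from the commercial enone 1.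

## Roads not taken

Alternative 1: Cuts C1–C10 and C5–C6 at the cyclopentane and leaves ring B open. In the forward step a chiral copper catalyst (for example CuBr·SMe2 with a chiral diphosphine) adds a two-carbon acetal Grignard reagent to 3-methylcyclopent-2-en-1-one A1, and the magnesium enolate is trapped at C5 by a ketal-protected keto aldehyde to give the aldol A2.
- Merits: C1 comes from catalyst control, and three stereocentres and two C–C bonds form in one flask. In one respect it is better than the chosen plan: the C4 ketone of A2 lies next to an sp3 C5 that carries the C6 chain, so an isopropyl nucleophile should add anti to that chain and to the methyl without the four-step relay of steps 7–10.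
- Weak points: asymmetric conjugate addition to a β-substituted cyclopentenone is the least dependable case of that reaction. The aldehyde partner is enolisable, and C6 rests on an open aldol transition state. A2 is a retro-aldol-prone β-hydroxy ketone at the moment the isopropyl group has to be added. Ring B is still unmade: C8–C9 must later be closed as a seven-membered ring by carbonyl coupling, and a pinacol closure would favour the cis-diol, so an alkene and epoxide would still be needed.
- Comparison: the chosen plan has both rings in place after step 5, buys ring B ready-made and carries the C6 oxygen from the first step.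

Alternative 2: Cuts C6–C7 of ring B. Me2AlCl promotes a carbonyl-ene reaction between a C6 aldehyde on the cyclopentane and an isopropenyl group at the end of the C10–C9 chain. This closes ring B and gives A3 with the C6 carbinol, an exocyclic methylene on C8 and the C9 oxygen already present as a silyl ether.
- Merits: for the late stage this road is better. The C9 oxygen never has to be introduced into a ring, C8 would become a tertiary alcohol by hydration of the methylene group, and neither the deconjugation nor the acid opening of an epoxide beside a free C4 hydroxyl is needed.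
- Weak points: the ene substrate already contains C1, C4, C5 and C9, so the quaternary centre and the tertiary carbinol have to be built beforehand in a long linear sequence. Seven-membered ene closures are slow, and the Lewis acid endangers the tertiary silyl ether. The C6 configuration and the face of the later hydration at C8 depend on the conformation of a flexible ring.
- Comparison: the chosen plan solves C1 and ring A in one step and leaves the difficulty in ring B, where the reactions are ordinary.

Alternative 3: Cuts C1–C5 and C6–C7 and closes both rings at once. A cationic rhodium–bisphosphine catalyst such as [Rh(BINAP)]SbF6 joins a siloxy-substituted vinylcyclopropane (C1=C10 with C9, C8, C7) to a tethered ynone (C5≡C6) and gives the dienone A4.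
- Merits: its step economy is better than anything in the chosen plan. The bicyclic core, the C4 ketone, the C8 methyl and the C9 oxygen arrive in one catalytic step, whereas the chosen plan spends about seven steps on C8 and C9.
- Weak points: C1 would be a quaternary centre formed enantioselectively from a 1,1-disubstituted alkene terminus, for which there is little support. The cyclopropane must already carry the C8 stereocentre. C6 emerges as an unoxygenated alkene carbon, so C6–O and C5–H would have to be introduced by conjugate oxygenation and protonation with no directing group. C8 needs an oxygen on a fully substituted carbon while the enol ether points towards C10.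
- Comparison: the chosen plan carries the C6 oxygen from the start and uses it twice, first as the controlling stereocentre and then as the enol ether.

Key step: step 5

## Route

Remark on the chemistry: compounds 1, 5 and 23 are taken as purchasable; the phenol is carried as its benzyl ether, and the C6 ether is triisopropylsilyl because its enol ether in 8 should be more robust than that of a smaller silyl group.

Step 1
Reactants: 1 3-methylcyclohept-2-en-1-one
Product: 2 2-iodo-3-methylcyclohept-2-en-1-one
Conditions: I2, DMAP (cat.), K2CO3, THF/H2O (1:1), rt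
Reagents that add atoms: iodine, II
Why: α-Iodination of the enone by amine conjugate addition, iodination of the enolate and elimination (Baylis–Hillman-type mechanism); DMAP is used because the β-carbon is substituted.

Step 2
Reactants: 2 2-iodo-3-methylcyclohept-2-en-1-one
Product: 3 (R)-2-iodo-3-methylcyclohept-2-en-1-ol
Conditions: (S)-2-methyl-CBS-oxazaborolidine (20 mol %), BH3·SMe2, THF, −20 °C; MeOH
Reagents that add atoms: none
Why: Corey–Bakshi–Shibata reduction; the iodoalkenyl arm acts as the large substituent, so the (S)-catalyst should give the (R)-carbinol (same sense as acetophenone to (R)-1-phenylethanol). This centre later steers the electrocyclisation.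

Step 3
Reactants: 3 (R)-2-iodo-3-methylcyclohept-2-en-1-ol
Product: 4 (R)-[(2-iodo-3-methylcyclohept-2-en-1-yl)oxy]triisopropylsilane
Conditions: i-Pr3SiOTf, 2,6-lutidine, CH2Cl2, 0 °C
Reagents that add atoms: triisopropylsilyl trifluoromethanesulfonate, CC(C)[Si](C(C)C)(C(C)C)OS(=O)(=O)C(F)(F)F
Why: Silylation of a hindered secondary allylic alcohol with a silyl triflate; the bulky group is chosen for shielding in step 5 and for the stability of the enol ether in 8.

Step 4
Reactants: 4 (R)-[(2-iodo-3-methylcyclohept-2-en-1-yl)oxy]triisopropylsilane; 5 N-methoxy-N-methylacrylamide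
Product: 7 (R)-1-[2-methyl-7-(triisopropylsilyloxy)cyclohept-1-en-1-yl]prop-2-en-1-one, via vinyllithium 6 (not isolated)
Conditions: t-BuLi (2.1 equiv), Et2O, −78 °C; then 5, −78 to −40 °C; poured into cold 1 M HCl
Reagents that add atoms: N-methoxy-N-methylacrylamide (5), C=CC(=O)N(C)OC
Why: Iodine–lithium exchange gives vinyllithium 6 (β-elimination of the silyloxy group would need a cyclic allene and should not occur), which adds once to the N-methoxy-N-methylamide (Weinreb ketone synthesis). The chelated adduct collapses only on the acidic quench, which also keeps the liberated amine from adding to the vinyl ketone.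

Step 5
Reactants: 7 (R)-1-[2-methyl-7-(triisopropylsilyloxy)cyclohept-1-en-1-yl]prop-2-en-1-one
Product: 8 (1S)-1-methyl-6-(triisopropylsilyloxy)bicyclo[5.3.0]dec-5-en-4-one
Conditions: BF3·OEt2 (1.5 equiv), 2,6-di-tert-butyl-4-methylpyridine (1.2 equiv), CH2Cl2, −78 to −20 °C; aq NaHCO3
Reagents that add atoms: none
Why: BF3 binds the carbonyl oxygen of 7 and gives a 3-oxidopentadienyl cation that closes by thermal conrotatory 4π electrocyclisation (Nazarov cyclisation; ring A closes through the new C1–C2 bond, formally a 5-endo closure); the closest known reaction type is the Lewis-acid Nazarov cyclisation of cycloalkenyl vinyl ketones whose sense of rotation is set by a ring stereocentre beside the dienone. The only new stereocentre is C1, and only this terminus reports the torquoselectivity because C2 is unsubstituted. In the reactive conformer the C6–O bond stands pseudo-axial on the β face (this avoids allylic strain between the silyloxy group and the acyl carbon) and C7 lies on the α face; the conrotation that lets C10 follow C7 to the α face turns the inside methyl group to the β face and joins C2 to the α lobe of C1, anti to the silyloxy group, whereas the opposite rotation would drive C10 into that group. BF3 is monodentate, so no chelate can pull the ether oxygen into the dienone plane and cancel this bias. In the oxyallyl cation the charge rests mainly on the fully substituted C5; the new 1,3-interaction between the C1 methyl and the silyloxy group turns the C6–H bond into line with the empty orbital, and the hindered pyridine removes this proton, not one on C2, because the product is a tetrasubstituted donor–acceptor enol ether. The C6 stereocentre is thereby spent, but its oxygen survives as the silyl enol ether that keeps C6 and C4 distinct. The step needs torquoselectivity (secured by the C6 stereocentre) and regioselective termination (secured by the charge distribution and the C6 oxygen); the low temperature and the bulk of the silyl group are meant to protect the enol ether.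

Step 6
Reactants: 8 (1S)-1-methyl-6-(triisopropylsilyloxy)bicyclo[5.3.0]dec-5-en-4-one
Product: 10 (1S)-4-isopropyl-1-methylbicyclo[5.3.0]dec-4-en-6-one, via tertiary carbinol 9 (not isolated)
Conditions: i-PrMgCl, CeCl3, THF, −78 to 0 °C; then 2 M HCl, THF, rt
Reagents that add atoms: isopropylmagnesium chloride, CC(C)[Mg]Cl
Why: Organocerium 1,2-addition to the hindered, enolisable vinylogous ester carbonyl, then acid-induced ionisation of the tertiary allylic alcohol and hydrolysis of the silyl enol ether (Stork–Danheiser-type transposition) give the C4=C5 enone. Both C4 epimers of 9 converge, so the weak facial bias of the planar bicycle at C4 has no consequence.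

Step 7
Reactants: 10 (1S)-4-isopropyl-1-methylbicyclo[5.3.0]dec-4-en-6-one
Product: 11 (1S,6R)-4-isopropyl-1-methylbicyclo[5.3.0]dec-4-en-6-ol (6β-hydroxyl)
Conditions: (S)-2-methyl-CBS-oxazaborolidine (1.0 equiv), catecholborane, toluene, −60 to −40 °C
Reagents that add atoms: none
Why: Corey–Bakshi–Shibata reduction under catalyst control: the fully substituted alkenyl arm (C5) is the large group and C7H2 the small one, so the (S)-catalyst should give the (6R)-alcohol with the hydroxyl on the β face. Catecholborane avoids conjugate reduction.

Step 8
Reactants: 11 (1S,6R)-4-isopropyl-1-methylbicyclo[5.3.0]dec-4-en-6-ol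
Product: 12 4β,5β-epoxy-4α-isopropyl-1β-methylbicyclo[5.3.0]decan-6β-ol
Conditions: VO(acac)2 (5 mol %), t-BuOOH (decane), CH2Cl2, 0 °C to rt
Reagents that add atoms: tert-butyl hydroperoxide, CC(C)(C)OO
Why: Vanadium-catalysed hydroxyl-directed epoxidation of the allylic alcohol: with H6 in the alkene plane (allylic strain with the isopropyl group) the 6β-hydroxyl sits over the β face and delivers the oxygen there. This sets the C4–O bond β and the isopropyl group α.

Step 9
Reactants: 12 4β,5β-epoxy-4α-isopropyl-1β-methylbicyclo[5.3.0]decan-6β-ol
Product: 13 4β,5β-epoxy-4α-isopropyl-1β-methylbicyclo[5.3.0]decan-6-one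
Conditions: Dess–Martin periodinane, NaHCO3, CH2Cl2, 0 °C to rt
Reagents that add atoms: none
Why: Dess–Martin oxidation of the secondary alcohol under buffered conditions that spare the acid-labile tetrasubstituted epoxide; the C6 stereocentre has done its work and is removed.

Step 10
Reactants: 13 4β,5β-epoxy-4α-isopropyl-1β-methylbicyclo[5.3.0]decan-6-one
Product: 14 4β-hydroxy-4α-isopropyl-1β-methyl-5αH-bicyclo[5.3.0]decan-6-one
Conditions: SmI2 (2.5 equiv), THF/MeOH (4:1), −78 °C; pH 7 buffer
Reagents that add atoms: none
Why: Samarium diiodide cleaves the Cα–O bond of the α,β-epoxy ketone by two single-electron transfers (the established reduction of epoxy ketones to aldols) and leaves the C4–O bond untouched, so the 4β-hydroxyl is retained. Methanol should protonate the samarium enolate at C5 on the α face, away from the angular methyl and the samarium-bound C4 alkoxide; this trans-fused isomer should also be the more stable one because the C5–C6 bond is anti to the isopropyl group.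

Step 11
Reactants: 14 4β-hydroxy-4α-isopropyl-1β-methyl-5αH-bicyclo[5.3.0]decan-6-one
Product: 16 4α-isopropyl-1β-methyl-4β-(trimethylsilyloxy)-5αH-bicyclo[5.3.0]dec-7-en-6-one, via bis(trimethylsilyl) compound 15 (not isolated)
Conditions: LiN(i-Pr)2 (2.4 equiv), Me3SiCl (3 equiv, present from the start), THF, −78 to 0 °C; then Pd(OAc)2 (1.1 equiv), MeCN, rt
Reagents that add atoms: chlorotrimethylsilane, C[Si](C)(C)Cl
Why: Kinetic deprotonation occurs at C7 (C5–H lies between two quaternary carbons), and the silyl chloride traps both the enolate and the tertiary alkoxide before retro-aldol cleavage can start. Saegusa–Ito oxidation of the silyl enol ether 15 then gives the C7=C8 enone, and the tertiary silyl ether stays as protection of the aldol unit.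

Step 12
Reactants: 16 4α-isopropyl-1β-methyl-4β-(trimethylsilyloxy)-5αH-bicyclo[5.3.0]dec-7-en-6-one
Product: 18 4α-isopropyl-1β,8-dimethyl-4β-(trimethylsilyloxy)-5αH-bicyclo[5.3.0]dec-7-en-6-one, via silyl enol ether 17 (not isolated)
Conditions: MeMgBr, CuBr·SMe2 (10 mol %), Me3SiCl, HMPA, THF, −78 °C; then Pd(OAc)2 (1.1 equiv), MeCN, rt
Reagents that add atoms: methylmagnesium bromide, C[Mg]Br
Why: Copper-catalysed conjugate addition of the methyl Grignard reagent, accelerated and trapped by the silyl chloride, places the methyl group on C8. A second Saegusa–Ito oxidation of 17 restores the C7=C8 enone, so the C8 configuration in 17 does not matter.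

Step 13
Reactants: 18 4α-isopropyl-1β,8-dimethyl-4β-(trimethylsilyloxy)-5αH-bicyclo[5.3.0]dec-7-en-6-one
Product: 19 4α-isopropyl-1β,8-dimethyl-4β-(trimethylsilyloxy)-5αH-bicyclo[5.3.0]dec-8-en-6-one
Conditions: LiN(i-Pr)2 (1.3 equiv), HMPA, THF, −78 °C; then AcOH, −78 °C
Reagents that add atoms: none
Why: Deconjugation through the extended enolate: with the α' hydrogen (C5–H) shielded, the amide base should remove the ring γ-hydrogen at C9 and give the more substituted endocyclic dienolate. Kinetic protonation at C7 at low temperature then gives the β,γ-unsaturated ketone.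

Step 14
Reactants: 19 4α-isopropyl-1β,8-dimethyl-4β-(trimethylsilyloxy)-5αH-bicyclo[5.3.0]dec-8-en-6-one
Product: 20 4β-hydroxy-4α-isopropyl-1β,8-dimethyl-5αH-bicyclo[5.3.0]dec-8-en-6-one
Conditions: HF·pyridine, pyridine, THF, 0 °C
Reagents that add atoms: none
Why: Buffered HF cleaves the trimethylsilyl ether without base, so the β,γ-enone should not be reconjugated and the aldol unit is not exposed to retro-aldol conditions.

Step 15
Reactants: 20 4β-hydroxy-4α-isopropyl-1β,8-dimethyl-5αH-bicyclo[5.3.0]dec-8-en-6-one
Product: 21 4α-isopropyl-1β,8-dimethyl-5αH-bicyclo[5.3.0]dec-8-ene-4β,6α-diol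
Conditions: Me4NBH(OAc)3, MeCN/AcOH (1:1), −30 to −20 °C
Reagents that add atoms: none
Why: Evans–Saksena reduction: the C4 hydroxyl exchanges onto boron and hydride is delivered internally to the β face of C6 (axial attack), giving the equatorial 6α-alcohol, the 1,3-anti diol. External hydrides would be pushed to the other face by the 1,3-diaxial C1 methyl group.

Step 16
Reactants: 21 4α-isopropyl-1β,8-dimethyl-5αH-bicyclo[5.3.0]dec-8-ene-4β,6α-diol
Product: 22 8α,9α-epoxy-4α-isopropyl-1β,8β-dimethyl-5αH-bicyclo[5.3.0]decane-4β,6α-diol
Conditions: m-CPBA, NaHCO3, CH2Cl2, 0 °C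
Reagents that add atoms: 3-chloroperbenzoic acid, OOC(=O)c1cccc(Cl)c1
Why: Peracid epoxidation of the trisubstituted alkene from the α face: the β face at C9 is covered by the axial C1 methyl group, and the 6α-hydroxyl can assist by hydrogen bonding. The alcohols are inert.

Step 17
Reactants: 22 8α,9α-epoxy-4α-isopropyl-1β,8β-dimethyl-5αH-bicyclo[5.3.0]decane-4β,6α-diol; 23 4-(benzyloxy)benzoic acid
Product: 24 8α,9α-epoxy-4β-hydroxy-4α-isopropyl-1β,8β-dimethyl-5αH-bicyclo[5.3.0]decan-6α-yl 4-(benzyloxy)benzoate
Conditions: DCC, DMAP, CH2Cl2, rt
Reagents that add atoms: 4-(benzyloxy)benzoic acid (23), O=C(O)c1ccc(OCc2ccccc2)cc1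
Why: Steglich esterification; only the secondary C6 hydroxyl reacts, the tertiary C4 hydroxyl is too hindered, and the neutral conditions spare the epoxide. The benzyl ether prevents self-acylation of the phenol.

Step 18
Reactants: 24 8α,9α-epoxy-4β-hydroxy-4α-isopropyl-1β,8β-dimethyl-5αH-bicyclo[5.3.0]decan-6α-yl 4-(benzyloxy)benzoate
Product: 25 4β,8β,9α-trihydroxy-4α-isopropyl-1β,8α-dimethyl-5αH-bicyclo[5.3.0]decan-6α-yl 4-(benzyloxy)benzoate
Conditions: HClO4 (0.1 M aq, cat.), THF/H2O (3:1), 0 °C to rt
Reagents that add atoms: water, O
Why: Acid-catalysed hydrolysis of the trisubstituted epoxide: water attacks the tertiary C8 anti to the breaking C–O bond (β face, inversion at C8) while C9 keeps its α oxygen, which gives the trans 8β,9α-diol. The ester lies on the α face and cannot take part.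

Step 19
Reactants: 25 4β,8β,9α-trihydroxy-4α-isopropyl-1β,8α-dimethyl-5αH-bicyclo[5.3.0]decan-6α-yl 4-(benzyloxy)benzoate
Product: 26 4β,8β,9α-trihydroxy-4α-isopropyl-1β,8α-dimethyl-5αH-bicyclo[5.3.0]decan-6α-yl 4-hydroxybenzoate (CNP0197754.1)
Conditions: H2 (1 atm), Pd/C (10%), EtOAc, rt
Reagents that add atoms: none
Why: Hydrogenolysis of the aryl benzyl ether under neutral conditions; no alkene or epoxide remains, and the aryl ester and the alcohols are inert.

## Compound list

1 | 3-methylcyclohept-2-en-1-one | CC1=CC(=O)CCCC1 | starting material
2 | 2-iodo-3-methylcyclohept-2-en-1-one | CC1=C(I)C(=O)CCCC1 | intermediate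
3 | (R)-2-iodo-3-methylcyclohept-2-en-1-ol | IC1=C(C)CCCC[C@H]1O | intermediate
4 | (R)-[(2-iodo-3-methylcyclohept-2-en-1-yl)oxy]triisopropylsilane | IC1=C(C)CCCC[C@H]1O[Si](C(C)C)(C(C)C)C(C)C | intermediate
5 | N-methoxy-N-methylacrylamide | C=CC(=O)N(C)OC | starting material
6 | (R)-[2-methyl-7-(triisopropylsilyloxy)cyclohept-1-en-1-yl]lithium | [Li]C1=C(C)CCCC[C@H]1O[Si](C(C)C)(C(C)C)C(C)C | intermediate
7 | (R)-1-[2-methyl-7-(triisopropylsilyloxy)cyclohept-1-en-1-yl]prop-2-en-1-one | C=CC(=O)C1=C(C)CCCC[C@H]1O[Si](C(C)C)(C(C)C)C(C)C | intermediate
8 | (1S)-1-methyl-6-(triisopropylsilyloxy)bicyclo[5.3.0]dec-5-en-4-one | O=C1CC[C@]2(C)CCCCC(O[Si](C(C)C)(C(C)C)C(C)C)=C21 | intermediate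
9 | 4-isopropyl-1β-methyl-6-(triisopropylsilyloxy)bicyclo[5.3.0]dec-5-en-4-ol (both C4 epimers) | CC(C)C1(O)CC[C@]2(C)CCCCC(O[Si](C(C)C)(C(C)C)C(C)C)=C21 | intermediate
10 | (1S)-4-isopropyl-1-methylbicyclo[5.3.0]dec-4-en-6-one | CC(C)C1=C2[C@](C)(CC1)CCCCC2=O | intermediate
11 | (1S,6R)-4-isopropyl-1-methylbicyclo[5.3.0]dec-4-en-6-ol | CC(C)C1=C2[C@](C)(CC1)CCCC[C@H]2O | intermediate
12 | 4β,5β-epoxy-4α-isopropyl-1β-methylbicyclo[5.3.0]decan-6β-ol | CC(C)[C@]1(O2)CC[C@]3(C)CCCC[C@@H](O)[C@@]312 | intermediate
13 | 4β,5β-epoxy-4α-isopropyl-1β-methylbicyclo[5.3.0]decan-6-one | CC(C)[C@]1(O2)CC[C@]3(C)CCCCC(=O)[C@@]312 | intermediate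
14 | 4β-hydroxy-4α-isopropyl-1β-methyl-5αH-bicyclo[5.3.0]decan-6-one | CC(C)[C@]1(O)CC[C@]2(C)CCCCC(=O)[C@H]21 | intermediate
15 | 4α-isopropyl-1β-methyl-4β,6-bis(trimethylsilyloxy)-5αH-bicyclo[5.3.0]dec-6-ene | CC(C)[C@]1(O[Si](C)(C)C)CC[C@]2(C)CCCC=C(O[Si](C)(C)C)[C@H]21 | intermediate
16 | 4α-isopropyl-1β-methyl-4β-(trimethylsilyloxy)-5αH-bicyclo[5.3.0]dec-7-en-6-one | CC(C)[C@]1(O[Si](C)(C)C)CC[C@]2(C)CCC=CC(=O)[C@H]21 | intermediate
17 | 4α-isopropyl-1β,8-dimethyl-4β,6-bis(trimethylsilyloxy)-5αH-bicyclo[5.3.0]dec-6-ene (C8 epimers) | CC(C)[C@]1(O[Si](C)(C)C)CC[C@]2(C)CCC(C)C=C(O[Si](C)(C)C)[C@H]21 | intermediate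
18 | 4α-isopropyl-1β,8-dimethyl-4β-(trimethylsilyloxy)-5αH-bicyclo[5.3.0]dec-7-en-6-one | CC(C)[C@]1(O[Si](C)(C)C)CC[C@]2(C)CCC(C)=CC(=O)[C@H]21 | intermediate
19 | 4α-isopropyl-1β,8-dimethyl-4β-(trimethylsilyloxy)-5αH-bicyclo[5.3.0]dec-8-en-6-one | CC(C)[C@]1(O[Si](C)(C)C)CC[C@]2(C)CC=C(C)CC(=O)[C@H]21 | intermediate
20 | 4β-hydroxy-4α-isopropyl-1β,8-dimethyl-5αH-bicyclo[5.3.0]dec-8-en-6-one | CC(C)[C@]1(O)CC[C@]2(C)CC=C(C)CC(=O)[C@H]21 | intermediate
21 | 4α-isopropyl-1β,8-dimethyl-5αH-bicyclo[5.3.0]dec-8-ene-4β,6α-diol | CC(C)[C@]1(O)CC[C@]2(C)CC=C(C)C[C@H](O)[C@H]21 | intermediate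
22 | 8α,9α-epoxy-4α-isopropyl-1β,8β-dimethyl-5αH-bicyclo[5.3.0]decane-4β,6α-diol | CC(C)[C@]1(O)CC[C@]2(C)C[C@@H]3O[C@]3(C)C[C@H](O)[C@H]21 | intermediate
23 | 4-(benzyloxy)benzoic acid | O=C(O)c1ccc(OCc2ccccc2)cc1 | starting material
24 | 8α,9α-epoxy-4β-hydroxy-4α-isopropyl-1β,8β-dimethyl-5αH-bicyclo[5.3.0]decan-6α-yl 4-(benzyloxy)benzoate | CC(C)[C@]1(O)CC[C@]2(C)C[C@@H]3O[C@]3(C)C[C@H](OC(=O)c4ccc(OCc5ccccc5)cc4)[C@H]21 | intermediate
25 | 4β,8β,9α-trihydroxy-4α-isopropyl-1β,8α-dimethyl-5αH-bicyclo[5.3.0]decan-6α-yl 4-(benzyloxy)benzoate | CC(C)[C@]1(O)CC[C@]2(C)C[C@H](O)[C@@](C)(O)C[C@H](OC(=O)c3ccc(OCc4ccccc4)cc3)[C@H]21 | intermediate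
26 | 4β,8β,9α-trihydroxy-4α-isopropyl-1β,8α-dimethyl-5αH-bicyclo[5.3.0]decan-6α-yl 4-hydroxybenzoate (CNP0197754.1) | CC(C)[C@]1(O)CC[C@]2(C)C[C@H](O)[C@@](C)(O)C[C@H](OC(=O)c3ccc(O)cc3)[C@H]21 | target

## Step count and least certain steps

Total step count: 19. Longest linear sequence: 19 steps, from 1 to 26; 5 and 23 are purchased.

**Step 5 (key step).**
- What may go wrong: the two senses of conrotation may differ too little, so that C1 is set with low selectivity. The oxyallyl cation may lose a C2 proton instead of the C6 proton. It may also undergo a 1,2-hydride shift from C6 followed by loss of the silyl group, which would erase the distinction between the C4 and C6 oxygens. The unsubstituted vinyl ketone may polymerise before the slow closure onto the fully substituted terminus.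
- Fallback (abandons the electrocyclisation and sets C1 by a catalyst): starting from 1, a conjugate addition of [2-(2-isopropyl-1,3-dioxolan-2-yl)ethyl]magnesium bromide, catalysed by Cu(OTf)2 with a chiral N-heterocyclic carbene ligand, creates the quaternary centre and gives (S)-3-[2-(2-isopropyl-1,3-dioxolan-2-yl)ethyl]-3-methylcycloheptan-1-one F1. Aqueous acid removes the ketal and gives (S)-3-methyl-3-(4-methyl-3-oxopentyl)cycloheptan-1-one F2. Aldol condensation (KOH, MeOH) between C5 and the C4 ketone closes ring A and rejoins the route at 10.

**Step 10.**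
- What may go wrong: protonation of the enolate on the β face, which would give the cis ring fusion. If the C5 epimers then had to be equilibrated with base, loss of water from the aldol would compete.
- Fallback (hydrogen is transferred to C5 stereospecifically instead of by protonation): starting from 12, Me3SiOTf and i-Pr2NEt in CH2Cl2 at −78 °C silylate the hydroxyl and trigger the 1,2-hydride shift of the epoxy silyl ether from C6 to C5, anti to the breaking C5–O bond (non-aldol aldol rearrangement). This gives 4α-isopropyl-1β-methyl-4β-(trimethylsilyloxy)-5αH-bicyclo[5.3.0]decan-6-one F3, which is deprotonated and silylated as in step 11 and rejoins the route at 15. Its own weakness is competing ionisation at C4.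

**Step 13.**
- What may go wrong: removal of a methyl hydrogen instead of the C9 hydrogen, leading to the exocyclic alkene; reconjugation during the quench; or enolisation towards C5 followed by β-elimination of the silyloxy group.
- Fallback (soft enolisation in place of a strong base): starting from 18, t-BuMe2SiOTf and Et3N give the through-conjugated dienol ether 6-(tert-butyldimethylsilyloxy)-4α-isopropyl-1β,8-dimethyl-4β-(trimethylsilyloxy)-5αH-bicyclo[5.3.0]deca-6,8-diene F4 under near-thermodynamic control. Bu4NF buffered with AcOH at −78 °C releases the dienolate, protonates it at C7 and removes the trimethylsilyl ether, rejoining the route at 20.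

**Step 16.**
- What may go wrong: poor facial selectivity if ring B adopts a conformation in which the methyl group no longer covers C9.
- Fallback (reagent control in place of substrate control): Shi epoxidation of 21 with the enantiomer of the fructose-derived ketone that is matched to the α face (KHSO5 as 2KHSO5·KHSO4·K2SO4, buffered MeCN/H2O). It starts from 21, returns at 22 and makes no new compound.

**Step 18.**
- What may go wrong: intramolecular opening of the epoxide at C8 by the 4β-hydroxyl, which lies on the face from which water must attack; proton loss beside the developing C8 cation; or a hydride shift from C9.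
- Fallback (the competing nucleophile is masked): starting from 24, silylation of the tertiary hydroxyl (Et3SiCl, imidazole, DMAP, DMF) gives 8α,9α-epoxy-4α-isopropyl-1β,8β-dimethyl-4β-(triethylsilyloxy)-5αH-bicyclo[5.3.0]decan-6α-yl 4-(benzyloxy)benzoate F5. Hydrolysis under the conditions of step 18 gives 8β,9α-dihydroxy-4α-isopropyl-1β,8α-dimethyl-4β-(triethylsilyloxy)-5αH-bicyclo[5.3.0]decan-6α-yl 4-(benzyloxy)benzoate F6, and HF·pyridine removes the silyl group and rejoins the route at 25.

## Further compounds

F1 | step 5 | (S)-3-[2-(2-isopropyl-1,3-dioxolan-2-yl)ethyl]-3-methylcycloheptan-1-one | CC(C)C1(CC[C@]2(C)CCCCC(=O)C2)OCCO1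
F2 | step 5 | (S)-3-methyl-3-(4-methyl-3-oxopentyl)cycloheptan-1-one | CC(C)C(=O)CC[C@]1(C)CCCCC(=O)C1
F3 | step 10 | 4α-isopropyl-1β-methyl-4β-(trimethylsilyloxy)-5αH-bicyclo[5.3.0]decan-6-one | CC(C)[C@]1(O[Si](C)(C)C)CC[C@]2(C)CCCCC(=O)[C@H]21
F4 | step 13 | 6-(tert-butyldimethylsilyloxy)-4α-isopropyl-1β,8-dimethyl-4β-(trimethylsilyloxy)-5αH-bicyclo[5.3.0]deca-6,8-diene | CC(C)[C@]1(O[Si](C)(C)C)CC[C@]2(C)CC=C(C)C=C(O[Si](C)(C)C(C)(C)C)[C@H]21
F0 | step 16 | none | none
F5 | step 18 | 8α,9α-epoxy-4α-isopropyl-1β,8β-dimethyl-4β-(triethylsilyloxy)-5αH-bicyclo[5.3.0]decan-6α-yl 4-(benzyloxy)benzoate | CC(C)[C@]1(O[Si](CC)(CC)CC)CC[C@]2(C)C[C@@H]3O[C@]3(C)C[C@H](OC(=O)c4ccc(OCc5ccccc5)cc4)[C@H]21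
F6 | step 18 | 8β,9α-dihydroxy-4α-isopropyl-1β,8α-dimethyl-4β-(triethylsilyloxy)-5αH-bicyclo[5.3.0]decan-6α-yl 4-(benzyloxy)benzoate | CC(C)[C@]1(O[Si](CC)(CC)CC)CC[C@]2(C)C[C@H](O)[C@@](C)(O)C[C@H](OC(=O)c3ccc(OCc4ccccc4)cc3)[C@H]21
A1 | alternative 1 | 3-methylcyclopent-2-en-1-one | CC1=CC(=O)CC1
A2 | alternative 1 | 3-(1,3-dioxolan-2-ylmethyl)-2-[1-hydroxy-2-(2-methyl-1,3-dioxolan-2-yl)ethyl]-3-methylcyclopentan-1-one | O=C1CC[C@](C)(CC2OCCO2)[C@H]1[C@@H](O)CC3(C)OCCO3
A3 | alternative 2 | 9α-(tert-butyldimethylsilyloxy)-4α-isopropyl-1β-methyl-8-methylidene-4β-(triethylsilyloxy)-5αH-bicyclo[5.3.0]decan-6α-ol | CC(C)[C@]1(O[Si](CC)(CC)CC)CC[C@]2(C)C[C@H](O[Si](C)(C)C(C)(C)C)C(=C)C[C@H](O)[C@H]21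
A4 | alternative 3 | 9-(tert-butyldimethylsilyloxy)-1,8-dimethylbicyclo[5.3.0]deca-5,9-dien-4-one | O=C1CC[C@]2(C)C=C(O[Si](C)(C)C(C)(C)C)[C@H](C)CC=C21
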